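**Retrosynthetic overview**

1. Numbering (decalin): ring A = C1, C2, C3, C4, C4a, C8a; ring B = C4a, C5, C6, C7, C8, C8a; C11 = exocyclic alkene carbon, C12 = its CH2O, C13 = its CH3. The target is (3R,4aS,5R,6R,8aS), E at C8=C11, cis-fused.
2. Enabling feature: the skipped diene C2=C1–C8a–C8=C11 with oxygen on C12. The C1–C8a bond and the C12–O bond lie 1,4 across the tetrasubstituted C8=C11 alkene, which is the retron of a 1,4-carbo-oxygenation of the ring B diene C8a=C8–C11=C12.
3. Ring A is closed last: a (Z)-alkenyl iodide (C1) tethered to C4a undergoes Pd-catalysed 6-exo carbopalladation of that diene, and the allylpalladium is captured by an oxygen nucleophile at C12. This forms C1–C8a, the C8a stereocentre, the E-alkene and the C12–O bond in one operation.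
4. Ring B is bought: (S)-carvone supplies C4a–C8a, the C5 methyl, C11–C13 and the C6 oxygen. Its stereocentre steers the C4–C4a bond (Mukaiyama–Michael) and is then erased when the diene is made (dehydrogenation, deconjugation, reduction).
5. The side chain is grown from the ester (ynone, asymmetric transfer hydrogenation for C3, anti-carbomagnesiation/iodination for the Z-iodoalkene); after ring closure come formylation, desilylation and acetylation.

Key step: step 10

**Route**

Step 1
Reactants: 1 (S)-carvone; 2 tert-butyl[(1-methoxyethenyl)oxy]dimethylsilane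
Product: 4 methyl 2-[(1R,2R,5S)-2-methyl-3-oxo-5-(prop-1-en-2-yl)cyclohexyl]acetate, via silyl enol ether 3 (not isolated)
Conditions: HNTf2 (2 mol%), CH2Cl2, −78 °C; then 1 M HCl, THF, 0 °C
Reagents that add atoms: none
Why: Mukaiyama–Michael addition: the silyl triflimide generated in situ activates the enone and the ketene acetal attacks C4a axially on the face anti to the isopropenyl group (the facial course known for cuprate and allylsilane additions to carvone), which sets C4a from the carvone stereocentre; C5 is protonated without control on hydrolysis and remains epimerisable until step 3.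

Step 2
Reactants: 4 methyl 2-[(1R,2R,5S)-2-methyl-3-oxo-5-(prop-1-en-2-yl)cyclohexyl]acetate
Product: 6 methyl 2-[(1R,2R)-2-methyl-3-oxo-5-(prop-1-en-2-yl)cyclohex-4-en-1-yl]acetate, via lithium enolate 5 (not isolated)
Conditions: LDA, THF, −78 °C; then N-tert-butylbenzenesulfinimidoyl chloride, −78 °C
Reagents that add atoms: none
Why: Kinetic deprotonation with LDA takes the less substituted α-carbon C7 (the ester α-hydrogens are less acidic), and dehydrogenation of the lithium enolate by the sulfinimidoyl chloride (sulfur attack on C7, then syn-elimination of the sulfenamide across C7–C8) should give the C7=C8 enone conjugated with the isopropenyl group; the carvone stereocentre C8 is erased after it has set C4a.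

Step 3
Reactants: 6 methyl 2-[(1R,2R)-2-methyl-3-oxo-5-(prop-1-en-2-yl)cyclohex-4-en-1-yl]acetate
Product: 9 methyl 2-[(1S,5R,6R)-5-hydroxy-6-methyl-3-(prop-1-en-2-yl)cyclohex-2-en-1-yl]acetate, via potassium dienolate 7 (not isolated), via deconjugated ketone 8 (not isolated)
Conditions: KOtBu, tBuOH–THF, 0 °C to rt; inverse addition to AcOH (1 equiv per KOtBu), THF, −78 °C; then CeCl3·7H2O, NaBH4, MeOH, −78 °C
Reagents that add atoms: none
Why: Deconjugative protonation followed by Luche-type reduction: reversible deprotonation gives the extended dienolate by loss of a C8a hydrogen (C5 equilibrates through the α′-enolate to the trans relation with the C4a substituent), kinetic protonation at the α-carbon C7 moves the ring alkene to C8=C8a, and borohydride attacks the C6 carbonyl axially (sp2 C8 removes one 1,3-diaxial contact) before reconjugation, so that the C6 hydroxyl should come out equatorial and trans to the C5 methyl group.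

Step 4
Reactants: 9 methyl 2-[(1S,5R,6R)-5-hydroxy-6-methyl-3-(prop-1-en-2-yl)cyclohex-2-en-1-yl]acetate
Product: 10 methyl 2-[(1S,5R,6R)-5-{[tert-butyl(dimethyl)silyl]oxy}-6-methyl-3-(prop-1-en-2-yl)cyclohex-2-en-1-yl]acetate
Conditions: TBSCl, imidazole, DMF, rt
Reagents that add atoms: tert-butyldimethylsilyl chloride, CC(C)(C)[Si](C)(C)Cl
Why: Standard silylation of a secondary alcohol; the silyl ether withstands the organolithium, Grignard and palladium steps that follow.

Step 5
Reactants: 10 methyl 2-[(1S,5R,6R)-5-{[tert-butyl(dimethyl)silyl]oxy}-6-methyl-3-(prop-1-en-2-yl)cyclohex-2-en-1-yl]acetate; 11 ethynyltrimethylsilane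
Product: 12 1-[(1S,5R,6R)-5-{[tert-butyl(dimethyl)silyl]oxy}-6-methyl-3-(prop-1-en-2-yl)cyclohex-2-en-1-yl]-4-(trimethylsilyl)but-3-yn-2-one
Conditions: 11, n-BuLi, THF, −78 °C; BF3·OEt2; then 10, −78 °C; sat. NH4Cl at −78 °C
Reagents that add atoms: none
Why: BF3-mediated acylation of a lithium acetylide by an ester: the alkynyl borate adds once to the methyl ester and the tetrahedral adduct is stable at −78 °C, so the ynone is released only on quenching and no tertiary alcohol should form.

Step 6
Reactants: 12 1-[(1S,5R,6R)-5-{[tert-butyl(dimethyl)silyl]oxy}-6-methyl-3-(prop-1-en-2-yl)cyclohex-2-en-1-yl]-4-(trimethylsilyl)but-3-yn-2-one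
Product: 13 (2R)-1-[(1S,5R,6R)-5-{[tert-butyl(dimethyl)silyl]oxy}-6-methyl-3-(prop-1-en-2-yl)cyclohex-2-en-1-yl]-4-(trimethylsilyl)but-3-yn-2-ol
Conditions: Ru[(R,R)-TsNCH(Ph)CH(Ph)NH](p-cymene) (2 mol%), iPrOH, rt
Reagents that add atoms: none
Why: Noyori asymmetric transfer hydrogenation of an alkynyl ketone: the (R,R)-configured amido ruthenium catalyst transfers hydride and proton through its six-membered transition state with the alkyne as the directing π-substituent, which should set C3 as R under catalyst control irrespective of the remote ring stereocentres.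

Step 7
Reactants: 13 (2R)-1-[(1S,5R,6R)-5-{[tert-butyl(dimethyl)silyl]oxy}-6-methyl-3-(prop-1-en-2-yl)cyclohex-2-en-1-yl]-4-(trimethylsilyl)but-3-yn-2-ol
Product: 14 (2R)-1-[(1S,5R,6R)-5-{[tert-butyl(dimethyl)silyl]oxy}-6-methyl-3-(prop-1-en-2-yl)cyclohex-2-en-1-yl]but-3-yn-2-ol
Conditions: K2CO3, MeOH, rt
Reagents that add atoms: none
Why: Base-catalysed methanolysis of the alkynyl C–Si bond; the secondary silyl ether is stable to K2CO3 in methanol.

Step 8
Reactants: 14 (2R)-1-[(1S,5R,6R)-5-{[tert-butyl(dimethyl)silyl]oxy}-6-methyl-3-(prop-1-en-2-yl)cyclohex-2-en-1-yl]but-3-yn-2-ol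
Product: 16 (2R,3Z)-1-[(1S,5R,6R)-5-{[tert-butyl(dimethyl)silyl]oxy}-6-methyl-3-(prop-1-en-2-yl)cyclohex-2-en-1-yl]-4-iodo-3-methylbut-3-en-2-ol, via alkenylmagnesium alkoxide 15 (not isolated)
Conditions: MeMgBr (4 equiv), CuI (20 mol%), THF–Et2O, −10 °C to rt; then I2, THF, −78 to 0 °C; aq. Na2S2O3, NH4Cl
Reagents that add atoms: methylmagnesium bromide, C[Mg]Br; iodine, [I][I]
Why: Copper-catalysed anti-carbomagnesiation of a propargylic alcohol: the magnesium alkoxide directs methyl to C2 and magnesium to C1 on opposite faces (five-membered chelate), and iodinolysis of the C1–Mg bond with retention should give the Z-iodoalkene with iodine cis to C3, the geometry that ring closure needs; the reaction type is established for secondary propargylic alcohols and the diene does not react with the Grignard reagent.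

Step 9
Reactants: 16 (2R,3Z)-1-[(1S,5R,6R)-5-{[tert-butyl(dimethyl)silyl]oxy}-6-methyl-3-(prop-1-en-2-yl)cyclohex-2-en-1-yl]-4-iodo-3-methylbut-3-en-2-ol
Product: 17 tert-butyl{[(2R,3Z)-1-[(1S,5R,6R)-5-{[tert-butyl(dimethyl)silyl]oxy}-6-methyl-3-(prop-1-en-2-yl)cyclohex-2-en-1-yl]-4-iodo-3-methylbut-3-en-2-yl]oxy}dimethylsilane
Conditions: TBSOTf, 2,6-lutidine, CH2Cl2, −78 °C
Reagents that add atoms: tert-butyldimethylsilyl trifluoromethanesulfonate, CC(C)(C)[Si](C)(C)OS(=O)(=O)C(F)(F)F
Why: Silylation of the hindered secondary allylic alcohol with the silyl triflate; a silyl ether, unlike an allylic ester, cannot be ionised by zerovalent palladium in step 10.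

Step 10
Reactants: 17 tert-butyl{[(2R,3Z)-1-[(1S,5R,6R)-5-{[tert-butyl(dimethyl)silyl]oxy}-6-methyl-3-(prop-1-en-2-yl)cyclohex-2-en-1-yl]-4-iodo-3-methylbut-3-en-2-yl]oxy}dimethylsilane
Product: 21 (2E)-2-[(3R,4R,4aS,6R,8aS)-3,6-bis{[tert-butyl(dimethyl)silyl]oxy}-4,7-dimethyl-3,4,4a,5,6,8a-hexahydronaphthalen-1(2H)-ylidene]propan-1-ol, via alkenylpalladium iodide 18 (not isolated), via allylpalladium iodide 19 (not isolated), via allyl hydrogencarbonate 20 (not isolated)
Conditions: Pd(OAc)2 (10 mol%), PPh3 (30 mol%), KHCO3 (5 equiv), DMF–H2O (9:1), degassed, 60 °C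
Reagents that add atoms: potassium hydrogencarbonate, [K+].OC([O-])=O
Why: Proposed new method: oxidative addition of zerovalent palladium to the C1–I bond gives alkenylpalladium 18, which inserts the ring B alkene in a 6-exo-trig syn-carbopalladation (C1 to C8a, Pd to C8) to give the η3-allyl complex 19 spanning C8–C11–C12; hydrogencarbonate attacks the primary terminus C12 and the allyl hydrogencarbonate 20 loses CO2 to give the alcohol and zerovalent palladium. The closest known reactions are Heck-type insertions of 1,3-dienes that end in capture of the allylpalladium by an amine, carboxylate or phenoxide (Larock-type diene annulation, cyclisation–anion capture) and the palladium-catalysed conversion of allylic carbonates into allylic alcohols by hydrogencarbonate; their combination on an alkenyl iodide tethered to a 2-substituted diene is new. Ring A closes in the exo mode because the four-atom tether from C4a reaches only the near diene terminus C8a, and it delivers C1 to the face of C8a=C8 that carries the C4a–C4 bond, so the new stereocentre C8a should be set cis to C4a (cis ring fusion) by the existing C4a centre. The E geometry of the new C8=C11 alkene is inherited from the s-trans conformation of the diene (C12 on the C7 side), which is favoured for a diene with no cis substituent on its termini, and should persist because syn/anti exchange at the fully substituted allyl terminus C8 would need an η1-palladium on a tertiary carbon. The step needs capture of 19 to outrun β-hydride loss and needs attack at C12 rather than C8; the excess of a small anionic oxygen nucleophile, the phosphine ligand and the steric gap between a CH2 terminus and a quaternary ring carbon should secure both, and the alcohol product and the two silyl ethers are inert to zerovalent palladium.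

Step 11
Reactants: 21 (2E)-2-[(3R,4R,4aS,6R,8aS)-3,6-bis{[tert-butyl(dimethyl)silyl]oxy}-4,7-dimethyl-3,4,4a,5,6,8a-hexahydronaphthalen-1(2H)-ylidene]propan-1-ol
Product: 22 (2E)-2-[(3R,4R,4aS,6R,8aS)-3,6-bis{[tert-butyl(dimethyl)silyl]oxy}-4,7-dimethyl-3,4,4a,5,6,8a-hexahydronaphthalen-1(2H)-ylidene]propyl formate
Conditions: acetic formic anhydride, pyridine, CH2Cl2, 0 °C
Reagents that add atoms: acetic formic anhydride, CC(=O)OC=O
Why: Formylation of the primary allylic alcohol with the mixed anhydride, which transfers its formyl group because the formyl carbonyl is the less hindered and more electrophilic one.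

Step 12
Reactants: 22 (2E)-2-[(3R,4R,4aS,6R,8aS)-3,6-bis{[tert-butyl(dimethyl)silyl]oxy}-4,7-dimethyl-3,4,4a,5,6,8a-hexahydronaphthalen-1(2H)-ylidene]propyl formate
Product: 23 (2E)-2-[(3R,4R,4aS,6R,8aS)-3,6-dihydroxy-4,7-dimethyl-3,4,4a,5,6,8a-hexahydronaphthalen-1(2H)-ylidene]propyl formate
Conditions: HF·pyridine, pyridine, THF, 0 °C to rt
Reagents that add atoms: none
Why: Fluoride-driven cleavage of both secondary silyl ethers under buffered, weakly acidic and non-nucleophilic conditions, which should leave the formate ester, the allylic C3 alcohol and the skipped diene untouched.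

Step 13
Reactants: 23 (2E)-2-[(3R,4R,4aS,6R,8aS)-3,6-dihydroxy-4,7-dimethyl-3,4,4a,5,6,8a-hexahydronaphthalen-1(2H)-ylidene]propyl formate
Product: 24 (2E)-2-[(3R,4R,4aS,6R,8aS)-3,6-bis(acetyloxy)-4,7-dimethyl-3,4,4a,5,6,8a-hexahydronaphthalen-1(2H)-ylidene]propyl formate (CNP0262962.1)
Conditions: Ac2O, pyridine, DMAP (10 mol%), CH2Cl2, 0 °C to rt
Reagents that add atoms: acetic anhydride, CC(=O)OC(C)=O
Why: Nucleophile-catalysed acetylation (DMAP) of the two secondary alcohols; no alcohol solvent or alkoxide is present, so the formate should not exchange.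

**Compound list**

1 | (S)-carvone, (5S)-2-methyl-5-(prop-1-en-2-yl)cyclohex-2-en-1-one | CC1=CC[C@@H](CC1=O)C(C)=C | starting material
2 | tert-butyl[(1-methoxyethenyl)oxy]dimethylsilane | C=C(OC)O[Si](C)(C)C(C)(C)C | starting material
3 | methyl 2-[(1R,5S)-3-{[tert-butyl(dimethyl)silyl]oxy}-2-methyl-5-(prop-1-en-2-yl)cyclohex-2-en-1-yl]acetate (silyl enol ether) | COC(=O)C[C@@H]1C(C)=C(O[Si](C)(C)C(C)(C)C)C[C@@H](C(C)=C)C1 | intermediate
4 | methyl 2-[(1R,2R,5S)-2-methyl-3-oxo-5-(prop-1-en-2-yl)cyclohexyl]acetate (C5 epimer drawn as trans; epimerisable) | COC(=O)C[C@@H]1[C@@H](C)C(=O)C[C@@H](C(C)=C)C1 | intermediate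
5 | kinetic lithium enolate of 4 (O–Li on C6, C6=C7) | COC(=O)C[C@@H]1[C@@H](C)C(O[Li])=C[C@@H](C(C)=C)C1 | intermediate
6 | methyl 2-[(1R,2R)-2-methyl-3-oxo-5-(prop-1-en-2-yl)cyclohex-4-en-1-yl]acetate | COC(=O)C[C@@H]1[C@@H](C)C(=O)C=C(C(C)=C)C1 | intermediate
7 | extended potassium dienolate of 6 (O–K on C6, C6=C7 and C8=C8a) | COC(=O)C[C@@H]1[C@@H](C)C(O[K])=CC(C(C)=C)=C1 | intermediate
8 | methyl 2-[(1S,6R)-6-methyl-5-oxo-3-(prop-1-en-2-yl)cyclohex-2-en-1-yl]acetate | COC(=O)C[C@@H]1[C@@H](C)C(=O)CC(C(C)=C)=C1 | intermediate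
9 | methyl 2-[(1S,5R,6R)-5-hydroxy-6-methyl-3-(prop-1-en-2-yl)cyclohex-2-en-1-yl]acetate | COC(=O)C[C@@H]1[C@@H](C)[C@H](O)CC(C(C)=C)=C1 | intermediate
10 | methyl 2-[(1S,5R,6R)-5-{[tert-butyl(dimethyl)silyl]oxy}-6-methyl-3-(prop-1-en-2-yl)cyclohex-2-en-1-yl]acetate | COC(=O)C[C@@H]1[C@@H](C)[C@H](O[Si](C)(C)C(C)(C)C)CC(C(C)=C)=C1 | intermediate
11 | ethynyltrimethylsilane | C#C[Si](C)(C)C | starting material
12 | 1-[(1S,5R,6R)-5-{[tert-butyl(dimethyl)silyl]oxy}-6-methyl-3-(prop-1-en-2-yl)cyclohex-2-en-1-yl]-4-(trimethylsilyl)but-3-yn-2-one | C[Si](C)(C)C#CC(=O)C[C@@H]1[C@@H](C)[C@H](O[Si](C)(C)C(C)(C)C)CC(C(C)=C)=C1 | intermediate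
13 | (2R)-1-[(1S,5R,6R)-5-{[tert-butyl(dimethyl)silyl]oxy}-6-methyl-3-(prop-1-en-2-yl)cyclohex-2-en-1-yl]-4-(trimethylsilyl)but-3-yn-2-ol | C[Si](C)(C)C#C[C@H](O)C[C@@H]1[C@@H](C)[C@H](O[Si](C)(C)C(C)(C)C)CC(C(C)=C)=C1 | intermediate
14 | (2R)-1-[(1S,5R,6R)-5-{[tert-butyl(dimethyl)silyl]oxy}-6-methyl-3-(prop-1-en-2-yl)cyclohex-2-en-1-yl]but-3-yn-2-ol | C#C[C@H](O)C[C@@H]1[C@@H](C)[C@H](O[Si](C)(C)C(C)(C)C)CC(C(C)=C)=C1 | intermediate
15 | bromomagnesium alkoxide and alkenylmagnesium bromide from anti-carbomagnesiation of 14 (Mg on C1 cis to C3) | Br[Mg]O[C@H](C[C@@H]1[C@@H](C)[C@H](O[Si](C)(C)C(C)(C)C)CC(C(C)=C)=C1)/C(C)=C\[Mg]Br | intermediate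
16 | (2R,3Z)-1-[(1S,5R,6R)-5-{[tert-butyl(dimethyl)silyl]oxy}-6-methyl-3-(prop-1-en-2-yl)cyclohex-2-en-1-yl]-4-iodo-3-methylbut-3-en-2-ol | O[C@H](C[C@@H]1[C@@H](C)[C@H](O[Si](C)(C)C(C)(C)C)CC(C(C)=C)=C1)/C(C)=C\I | intermediate
17 | tert-butyl{[(2R,3Z)-1-[(1S,5R,6R)-5-{[tert-butyl(dimethyl)silyl]oxy}-6-methyl-3-(prop-1-en-2-yl)cyclohex-2-en-1-yl]-4-iodo-3-methylbut-3-en-2-yl]oxy}dimethylsilane | CC(C)(C)[Si](C)(C)O[C@H](C[C@@H]1[C@@H](C)[C@H](O[Si](C)(C)C(C)(C)C)CC(C(C)=C)=C1)/C(C)=C\I | intermediate
18 | alkenylpalladium iodide from oxidative addition to 17 (divalent palladium on C1, phosphine ligands omitted) | CC(C)(C)[Si](C)(C)O[C@H](C[C@@H]1[C@@H](C)[C@H](O[Si](C)(C)C(C)(C)C)CC(C(C)=C)=C1)/C(C)=C\[Pd]I | intermediate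
19 | cyclised allylpalladium iodide over C8–C11–C12 (drawn as its σ-form on C12, phosphine ligands omitted) | CC(C)(C)[Si](C)(C)O[C@@H]1C[C@@H]2[C@@H](C)[C@H](O[Si](C)(C)C(C)(C)C)C/C(=C(/C)C[Pd]I)[C@@H]2C=C1C | intermediate
20 | hydrogencarbonate (carbonic acid monoester) of alcohol 21 at C12 | CC(C)(C)[Si](C)(C)O[C@@H]1C[C@@H]2[C@@H](C)[C@H](O[Si](C)(C)C(C)(C)C)C/C(=C(/C)COC(O)=O)[C@@H]2C=C1C | intermediate
21 | (2E)-2-[(3R,4R,4aS,6R,8aS)-3,6-bis{[tert-butyl(dimethyl)silyl]oxy}-4,7-dimethyl-3,4,4a,5,6,8a-hexahydronaphthalen-1(2H)-ylidene]propan-1-ol | CC(C)(C)[Si](C)(C)O[C@@H]1C[C@@H]2[C@@H](C)[C@H](O[Si](C)(C)C(C)(C)C)C/C(=C(/C)CO)[C@@H]2C=C1C | intermediate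
22 | (2E)-2-[(3R,4R,4aS,6R,8aS)-3,6-bis{[tert-butyl(dimethyl)silyl]oxy}-4,7-dimethyl-3,4,4a,5,6,8a-hexahydronaphthalen-1(2H)-ylidene]propyl formate | CC(C)(C)[Si](C)(C)O[C@@H]1C[C@@H]2[C@@H](C)[C@H](O[Si](C)(C)C(C)(C)C)C/C(=C(/C)COC=O)[C@@H]2C=C1C | intermediate
23 | (2E)-2-[(3R,4R,4aS,6R,8aS)-3,6-dihydroxy-4,7-dimethyl-3,4,4a,5,6,8a-hexahydronaphthalen-1(2H)-ylidene]propyl formate | O[C@@H]1C[C@@H]2[C@@H](C)[C@H](O)C/C(=C(/C)COC=O)[C@@H]2C=C1C | intermediate
24 | (2E)-2-[(3R,4R,4aS,6R,8aS)-3,6-bis(acetyloxy)-4,7-dimethyl-3,4,4a,5,6,8a-hexahydronaphthalen-1(2H)-ylidene]propyl formate (CNP0262962.1) | CC(=O)O[C@@H]1C[C@@H]2[C@@H](C)[C@H](OC(C)=O)C/C(=C(/C)COC=O)[C@@H]2C=C1C | target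

**Step count and risks**

Total step count: 13. Longest linear sequence: 13 steps from (S)-carvone (compounds 2 and 11 are purchased).

The three steps most likely to fail:

1. Key step (step 10, the proposed new method). What may go wrong: capture of the allylpalladium by hydrogencarbonate may be slower than β-hydride elimination, which would drain the intermediate into trienes, or the alkene geometry may erode through syn/anti exchange. The fallback sets out from 17 and uses known chemistry. The ring closure is run as a carboxylate-terminated Heck/allyl-capture cascade (Pd(OAc)2, PPh3, n-Bu4NOAc, DMF, 60 °C), in which acetate, a terminating nucleophile established for allylpalladium species formed by diene insertion, is delivered from the metal; this should give the bicyclic allylic acetate F1. Methanolysis of the primary acetate (K2CO3, MeOH, 0 °C) then comes back to the route at 21.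

2. Step 3. What may go wrong: the deconjugated ketone may reconjugate before it is reduced, C5 may not equilibrate fully, or hydride delivery to C6 may show poor facial selectivity. The fallback sets out from 6. The thermodynamic potassium dienolate (KOtBu, THF, 0 °C) is trapped on oxygen with acetic anhydride to give the isolable dienyl acetate F2, at which stage C5 epimers can be separated. Treatment of F2 with NaBH4 in MeOH–THF at 0 °C cleaves the enol acetate slowly, and the deconjugated ketone released is reduced at once (the classical enol acetate route from a conjugated enone to a homoallylic alcohol); this comes back to the route at 9.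

3. Step 1. What may go wrong: addition to the α-methylated enone may be slow, or the isopropenyl group may undergo acid-induced side reactions under silyl triflimide catalysis. The fallback sets out from 1. Base-mediated Michael addition of dimethyl malonate (NaOMe, MeOH, rt) should give the trans malonate adduct F3, and Krapcho demethoxycarbonylation (NaCl, wet DMSO, 150 °C) comes back to the route at 4.

**Further compounds**

F1 | step 10 | (2E)-2-[(3R,4R,4aS,6R,8aS)-3,6-bis{[tert-butyl(dimethyl)silyl]oxy}-4,7-dimethyl-3,4,4a,5,6,8a-hexahydronaphthalen-1(2H)-ylidene]propyl acetate | CC(C)(C)[Si](C)(C)O[C@@H]1C[C@@H]2[C@@H](C)[C@H](O[Si](C)(C)C(C)(C)C)C/C(=C(/C)COC(C)=O)[C@@H]2C=C1C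
F2 | step 3 | methyl 2-[(1S,6R)-5-(acetyloxy)-6-methyl-3-(prop-1-en-2-yl)cyclohexa-2,4-dien-1-yl]acetate | COC(=O)C[C@@H]1[C@@H](C)C(OC(C)=O)=CC(C(C)=C)=C1
F3 | step 1 | dimethyl 2-[(1S,2R,5S)-2-methyl-3-oxo-5-(prop-1-en-2-yl)cyclohexyl]propanedioate | COC(=O)C(C(=O)OC)[C@@H]1[C@@H](C)C(=O)C[C@@H](C(C)=C)C1
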